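**Plan**

- The target is an achiral depside. After removing the protecting groups, the retrosynthesis cuts both bonds of the inter-ring ester carbonyl: ring A C1–C(=O) and C(=O)–O at C4 of ring B.
- The enabling feature is that this carbonyl carbon is an isolated one-carbon unit between ring A C1 and the ring B oxygen para to the carboxyl. It can therefore enter as carbon monoxide between a ring A C1 iodide and the free 4-OH of benzyl divarate, whose 2-OH is tied to its own ester carbonyl by a hydrogen bond.
- Forward, ring A iodide 8 comes from 3,5-dimethoxyphenylacetic acid in four steps (Weinreb amide, propyl Grignard, dioxolane, iodination ortho to the side chain). Ring B partner 11 comes from divarinol in two steps (carboxylation, benzyl ester).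
- Both benzene rings are bought and no ring is formed. The two fragments and CO are joined in step 7, then the benzyl ester is hydrogenolysed, and BCl3 finally removes only the methyl ether beside the new ester carbonyl and unmasks the ketone.
- There is no stereocentre or double-bond geometry to set; the only stereocentre on the way is the transient racemic one in adduct 5.

Key step: step 7

Remark: a 1,3-dioxolane is not expected to survive BCl3, so the benzyl ester is removed first and the Lewis acid step is placed last, where loss of the ketal is wanted.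

**Route**

Step 1
Reactants: 1 3,5-dimethoxyphenylacetic acid
Product: 3 2-(3,5-dimethoxyphenyl)-N-methoxy-N-methylacetamide, via acyl imidazole 2 (not isolated)
Conditions: 1,1'-carbonyldiimidazole, CH2Cl2, rt; then MeNH(OMe)·HCl, rt
Reagents that add atoms: N,O-dimethylhydroxylamine hydrochloride, CNOC.Cl
Why: Carbonyldiimidazole activation converts the acid into acyl imidazole 2, which is aminolysed by the hydroxylamine set free from its hydrochloride by the imidazole already present (Weinreb amide formation).

Step 2
Reactants: 3 2-(3,5-dimethoxyphenyl)-N-methoxy-N-methylacetamide; 4 propylmagnesium bromide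
Product: 6 1-(3,5-dimethoxyphenyl)pentan-2-one, via magnesium hemiaminal adduct 5 (not isolated)
Conditions: PrMgBr (2 equiv), THF, 0 °C; 1 M HCl work-up
Reagents that add atoms: propylmagnesium bromide (4), CCC[Mg]Br
Why: In this Weinreb ketone synthesis the Grignard reagent should add once to give the chelated adduct 5, which cannot collapse before the acidic quench, so no tertiary alcohol forms and the excess reagent only makes up for some enolisation of the benzylic amide.

Step 3
Reactants: 6 1-(3,5-dimethoxyphenyl)pentan-2-one
Product: 7 2-[(3,5-dimethoxyphenyl)methyl]-2-propyl-1,3-dioxolane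
Conditions: HOCH2CH2OH, p-TsOH·H2O (cat.), toluene, reflux, Dean–Stark
Reagents that add atoms: ethylene glycol, OCCO
Why: Acid-catalysed ketalisation with azeotropic removal of water should drive the unhindered benzyl ketone to the dioxolane, and the aryl methyl ethers are inert to catalytic sulfonic acid.

Step 4
Reactants: 7 2-[(3,5-dimethoxyphenyl)methyl]-2-propyl-1,3-dioxolane
Product: 8 2-[(2-iodo-3,5-dimethoxyphenyl)methyl]-2-propyl-1,3-dioxolane
Conditions: NIS (1.05 equiv), MeCN, 0 °C → rt, dark
Reagents that add atoms: N-iodosuccinimide, O=C1CCC(=O)N1I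
Why: Electrophilic aromatic iodination of a resorcinol dimethyl ether by N-iodosuccinimide needs no added acid, so the ketal should survive, and the iodine should enter ortho to the side chain (para to one methoxy group), the two such positions being equivalent and the site between the two methoxy groups being the more shielded.

Step 5
Reactants: 9 divarinol (5-propylbenzene-1,3-diol)
Product: 10 divaric acid (2,4-dihydroxy-6-propylbenzoic acid)
Conditions: MeOMgOCO2Me (2 M in DMF), 120 °C; cold 2 M HCl
Reagents that add atoms: methylmagnesium carbonate (MeOMgOCO2Me), COC(=O)O[Mg]OC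
Why: Carboxylation with methylmagnesium carbonate (Stiles reagent) delivers CO2 within a magnesium phenoxide chelate to the ring carbon ortho to one hydroxyl and para to the other, the standard way from a 5-alkylresorcinol to the 2,4-dihydroxy-6-alkylbenzoic acid.

Step 6
Reactants: 10 divaric acid
Product: 11 benzyl divarate (benzyl 2,4-dihydroxy-6-propylbenzoate)
Conditions: BnBr (1.05 equiv), KHCO3, DMF, rt
Reagents that add atoms: benzyl bromide, BrCc1ccccc1
Why: Bicarbonate deprotonates only the carboxylic acid, so SN2 O-alkylation of the carboxylate by benzyl bromide should give the benzyl ester and leave both phenols free.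

Step 7
Reactants: 8 2-[(2-iodo-3,5-dimethoxyphenyl)methyl]-2-propyl-1,3-dioxolane; 12 carbon monoxide; 11 benzyl divarate
Product: 13 benzyl 4-({2,4-dimethoxy-6-[(2-propyl-1,3-dioxolan-2-yl)methyl]benzoyl}oxy)-2-hydroxy-6-propylbenzoate
Conditions: Pd(OAc)2 (5 mol %), Xantphos (6 mol %), Et3N (3 equiv), CO (1 atm), toluene, 90 °C
Reagents that add atoms: carbon monoxide (12), [C-]#[O+]
Why: Zerovalent palladium formed from Pd(OAc)2 and Xantphos inserts into the C–I bond of 8, carbon monoxide inserts into the aryl–palladium bond to give a divalent aroylpalladium iodide, and the triethylammonium phenoxide of 11 displaces iodide and the aryl ester is released by reductive elimination, returning zerovalent palladium. The closest known reaction type is the palladium-catalysed aryloxycarbonylation of aryl iodides with phenols under carbon monoxide, in which a wide-bite-angle diphosphine favours the acyl–oxygen reductive elimination. No ring is closed and no stereocentre is created; the step forms the ring A C1–C(=O) bond and the C(=O)–O bond to ring B. Chemoselectivity between the two hydroxyls of 11 is needed, and it is secured because the 2-OH is locked in a hydrogen bond to the adjacent benzyl ester carbonyl, which leaves the more acidic, unhindered 4-OH as the acyl acceptor. The side-chain ketone is held as the dioxolane so that no enol oxygen ortho to the aroylpalladium centre can trap it as an isocoumarin, and a small excess of 11 should keep the reaction to a single acylation.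

Step 8
Reactants: 13 benzyl 4-({2,4-dimethoxy-6-[(2-propyl-1,3-dioxolan-2-yl)methyl]benzoyl}oxy)-2-hydroxy-6-propylbenzoate
Product: 14 4-({2,4-dimethoxy-6-[(2-propyl-1,3-dioxolan-2-yl)methyl]benzoyl}oxy)-2-hydroxy-6-propylbenzoic acid
Conditions: H2 (1 atm), Pd/C (10 %), EtOAc, rt
Reagents that add atoms: none
Why: Catalytic hydrogenolysis cleaves the benzylic C–O bond of the benzyl ester under neutral conditions that should leave the aryl ester, the aryl methyl ethers and the dioxolane untouched, and the acid is carried on without storage.

Step 9
Reactants: 14 4-({2,4-dimethoxy-6-[(2-propyl-1,3-dioxolan-2-yl)methyl]benzoyl}oxy)-2-hydroxy-6-propylbenzoic acid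
Product: 15 2-hydroxy-4-{[2-hydroxy-4-methoxy-6-(2-oxopentyl)benzoyl]oxy}-6-propylbenzoic acid (target)
Conditions: BCl3 (5 equiv), CH2Cl2, −78 → 0 °C; then 1 M HCl, THF, rt
Reagents that add atoms: water, O
Why: BCl3 should bridge the inter-ring ester carbonyl oxygen and the neighbouring 2-methoxy oxygen of ring A in a six-membered chelate from which chloride removes only that methyl group while the unchelated 4-methoxy group stays (chelation-controlled ortho-demethylation), and the Lewis acid together with the aqueous acid of the work-up hydrolyses the dioxolane to the ketone.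

**Compound list**

1 | 3,5-dimethoxyphenylacetic acid | COc1cc(CC(=O)O)cc(OC)c1 | starting material
2 | 2-(3,5-dimethoxyphenyl)-1-(imidazol-1-yl)ethan-1-one (acyl imidazole) | COc1cc(CC(=O)n2ccnc2)cc(OC)c1 | intermediate
3 | 2-(3,5-dimethoxyphenyl)-N-methoxy-N-methylacetamide | COc1cc(CC(=O)N(C)OC)cc(OC)c1 | intermediate
4 | propylmagnesium bromide | CCC[Mg]Br | starting material
5 | bromomagnesium alkoxide of 1-(3,5-dimethoxyphenyl)-2-[methoxy(methyl)amino]pentan-2-ol (racemic, transient) | CCCC(O[Mg]Br)(Cc1cc(OC)cc(OC)c1)N(C)OC | intermediate
6 | 1-(3,5-dimethoxyphenyl)pentan-2-one | CCCC(=O)Cc1cc(OC)cc(OC)c1 | intermediate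
7 | 2-[(3,5-dimethoxyphenyl)methyl]-2-propyl-1,3-dioxolane | CCCC1(Cc2cc(OC)cc(OC)c2)OCCO1 | intermediate
8 | 2-[(2-iodo-3,5-dimethoxyphenyl)methyl]-2-propyl-1,3-dioxolane | CCCC1(Cc2cc(OC)cc(OC)c2I)OCCO1 | intermediate
9 | divarinol (5-propylbenzene-1,3-diol) | CCCc1cc(O)cc(O)c1 | starting material
10 | divaric acid (2,4-dihydroxy-6-propylbenzoic acid) | CCCc1cc(O)cc(O)c1C(=O)O | intermediate
11 | benzyl divarate (benzyl 2,4-dihydroxy-6-propylbenzoate) | CCCc1cc(O)cc(O)c1C(=O)OCc1ccccc1 | intermediate
12 | carbon monoxide | [C-]#[O+] | starting material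
13 | benzyl 4-({2,4-dimethoxy-6-[(2-propyl-1,3-dioxolan-2-yl)methyl]benzoyl}oxy)-2-hydroxy-6-propylbenzoate | CCCC1(Cc2cc(OC)cc(OC)c2C(=O)Oc2cc(O)c(C(=O)OCc3ccccc3)c(CCC)c2)OCCO1 | intermediate
14 | 4-({2,4-dimethoxy-6-[(2-propyl-1,3-dioxolan-2-yl)methyl]benzoyl}oxy)-2-hydroxy-6-propylbenzoic acid | CCCC1(Cc2cc(OC)cc(OC)c2C(=O)Oc2cc(O)c(C(=O)O)c(CCC)c2)OCCO1 | intermediate
15 | 2-hydroxy-4-{[2-hydroxy-4-methoxy-6-(2-oxopentyl)benzoyl]oxy}-6-propylbenzoic acid | CCCC(=O)Cc1cc(OC)cc(O)c1C(=O)Oc1cc(O)c(C(=O)O)c(CCC)c1 | target

**Step count and risks**

Total step count: 9. Longest linear sequence: 7 steps (steps 1, 2, 3, 4, 7, 8, 9); the ring B branch (steps 5, 6) joins at step 7.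

Steps most likely to fail:

Step 9. Opening of the ketal by the Lewis acid right beside the BCl3-activated aryl ester may let the side-chain oxygen and the ester carbonyl engage each other, with lactonisation and expulsion of the ring B phenol. Ether cleavage may also stop short or reach the 4-methoxy group. The fallback separates the events and keeps the carboxyl masked until a neutral last step. It sets out from 13: the ketone is released first under mild Brønsted acid (PPTS, acetone/H2O, 50 °C) to give benzyl 4-{[2,4-dimethoxy-6-(2-oxopentyl)benzoyl]oxy}-2-hydroxy-6-propylbenzoate F1. The chelated methyl ether is then cleaved on this neutral keto ester with BCl3 in CH2Cl2 held at −78 °C to give benzyl 2-hydroxy-4-{[2-hydroxy-4-methoxy-6-(2-oxopentyl)benzoyl]oxy}-6-propylbenzoate F2. Hydrogenolysis (H2, Pd/C, EtOAc) returns to the route at 15; any benzyl ester already lost to the Lewis acid is 15 itself.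

Step 7. Capture of the hindered, doubly ortho-substituted aroylpalladium intermediate by the weakly nucleophilic phenoxide may be slow, so that hydrodeiodination or catalyst decay takes over, or a second acylation at the 2-OH may occur. The fallback forms the same two bonds in two separate operations from 8. Iodine–lithium exchange (n-BuLi, THF, −78 °C) and a CO2 quench should give 2,4-dimethoxy-6-[(2-propyl-1,3-dioxolan-2-yl)methyl]benzoic acid F3. Steglich esterification of F3 with 11 (DCC, DMAP, CH2Cl2, rt), again at the non-chelated 4-OH, comes back to the route at 13.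

Step 5. Carboxylation may be incomplete, the product may lose CO2 again during the hot reaction or the acidic work-up, and some attack between the two hydroxyls is possible. The fallback builds the carboxyl by formylation and oxidation, starting from 9. Vilsmeier–Haack formylation (POCl3, DMF, then aqueous NaOAc) should give 2,4-dihydroxy-6-propylbenzaldehyde F4. Benzylation of both phenols (BnBr, K2CO3, DMF, 60 °C) gives 2,4-bis(benzyloxy)-6-propylbenzaldehyde F5. Pinnick oxidation (NaClO2, NaH2PO4, 2-methyl-2-butene, t-BuOH/H2O) gives 2,4-bis(benzyloxy)-6-propylbenzoic acid F6. Hydrogenolysis (H2, Pd/C, EtOAc) returns to the route at 10.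

Further compounds
F1 | step 9 | benzyl 4-{[2,4-dimethoxy-6-(2-oxopentyl)benzoyl]oxy}-2-hydroxy-6-propylbenzoate | CCCC(=O)Cc1cc(OC)cc(OC)c1C(=O)Oc1cc(O)c(C(=O)OCc2ccccc2)c(CCC)c1
F2 | step 9 | benzyl 2-hydroxy-4-{[2-hydroxy-4-methoxy-6-(2-oxopentyl)benzoyl]oxy}-6-propylbenzoate | CCCC(=O)Cc1cc(OC)cc(O)c1C(=O)Oc1cc(O)c(C(=O)OCc2ccccc2)c(CCC)c1
F3 | step 7 | 2,4-dimethoxy-6-[(2-propyl-1,3-dioxolan-2-yl)methyl]benzoic acid | CCCC1(Cc2cc(OC)cc(OC)c2C(=O)O)OCCO1
F4 | step 5 | 2,4-dihydroxy-6-propylbenzaldehyde | CCCc1cc(O)cc(O)c1C=O
F5 | step 5 | 2,4-bis(benzyloxy)-6-propylbenzaldehyde | CCCc1cc(OCc2ccccc2)cc(OCc2ccccc2)c1C=O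
F6 | step 5 | 2,4-bis(benzyloxy)-6-propylbenzoic acid | CCCc1cc(OCc2ccccc2)cc(OCc2ccccc2)c1C(=O)O
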